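**Retrosynthetic overview**
1. Target 9 ⇐ 8 (removal of eight O-benzyl groups) ⇐ 7 (removal of two O-acetyl groups).
2. Key disconnection: the diarylmethine C1–C8(flavan) bond. Both halves are the same monomer 5: one molecule is opened at O1–C2 and acts as electrophile, a second is arylated at C8.
3. The ring opening/arylation is a visible-light photoredox step steered by the 3-O-acetyl group (double inversion at C2, net retention).
4. 5 ⇐ (+)-catechin 1 by phenol benzylation and 3-O-acetylation; C3 of both halves and C2 of the lower half are carried unchanged from 1.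
5. Ring order: no ring is built; ring C of the upper half is opened, rings A to C of the lower half stay intact.

Assumption: commercial (+)-catechin is the (2R,3S) enantiomer, and the target is the 8-linked (1S,2S) chalcane–flavan dimer exactly as encoded in the SMILES.

**Step 1**
Reactants: 1 (+)-catechin; 2 benzyl bromide
Product: 3 (2R,3S)-5,7-bis(benzyloxy)-2-[3,4-bis(benzyloxy)phenyl]chroman-3-ol
Conditions: BnBr (4.4 equiv), K2CO3 (4.6 equiv), DMF, 0 °C → rt, argon
Reagents that add atoms: benzyl bromide BrCc1ccccc1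
Why: Williamson etherification in which K2CO3 deprotonates only the four phenols, so the secondary 3-OH stays free and no stereocentre is touched.

**Step 2**
Reactants: 3 (2R,3S)-5,7-bis(benzyloxy)-2-[3,4-bis(benzyloxy)phenyl]chroman-3-ol; 4 acetic anhydride
Product: 5 (2R,3S)-5,7-bis(benzyloxy)-2-[3,4-bis(benzyloxy)phenyl]chroman-3-yl acetate
Conditions: Ac2O (1.5 equiv), pyridine, 4-(dimethylamino)pyridine (5 mol %), CH2Cl2, rt
Reagents that add atoms: acetic anhydride CC(=O)OC(C)=O
Why: Nucleophile-catalysed O-acylation of the only free hydroxyl, with retention at C3, installs the participating group that later controls the new stereocentre.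

**Step 3**
Reactants: 5 (2R,3S)-5,7-bis(benzyloxy)-2-[3,4-bis(benzyloxy)phenyl]chroman-3-yl acetate (two molecules: one is ring-opened, one reacts through C8)
Product: 7 (2R,3S)-8-{(1S,2S)-2-acetoxy-1-[3,4-bis(benzyloxy)phenyl]-3-[2,4-bis(benzyloxy)-6-hydroxyphenyl]propyl}-5,7-bis(benzyloxy)-2-[3,4-bis(benzyloxy)phenyl]chroman-3-yl acetate, via trans-acetoxonium phenoxide zwitterion 6 (not isolated)
Conditions: 9-mesityl-3,6-di-tert-butyl-10-phenylacridinium tetrafluoroborate (5 mol %), 450 nm LEDs, (CF3)2CHOH/CH2Cl2 1:1, 0.3 M, argon, 10 °C, stopped at ca. 40% conversion (5 recovered and recycled)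
Reagents that add atoms: none
Why: Proposed new method: photoredox radical-cation mesolysis of a cyclic benzylic aryl ether coupled to an acyloxonium-directed Friedel–Crafts alkylation — the excited acridinium (about +2.0 V vs SCE) oxidises the trialkoxy ring A of 5 (about +1.4 V), which turns the O1 aryloxy group into an excellent nucleofuge; the equatorial 3-OAc carbonyl, antiperiplanar to the C2–O1 bond, displaces it from the rear (first inversion) to give the trans-acetoxonium ion and an aryloxyl radical, which the acridinyl radical (about −0.6 V) reduces to the phenoxide, closing a redox-neutral cycle at zwitterion 6; C8 of a second molecule of 5, the established site of Friedel–Crafts attack in 5,7-di-O-benzylflavans, then opens 6 at the benzylic carbon anti to the acetoxonium oxygen (second inversion), so the diarylmethine centre forms with net retention as (1S) under control of the catechin C3 centre; the closest known reaction types are photoredox mesolysis of alkoxyamine radical cations to carbocations, acyloxonium-directed 3,4-trans arylation at C4 of 3-O-acylflavans and C8 arylation of tetra-O-benzylcatechin in procyanidin synthesis.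

**Step 4**
Reactants: 7 (2R,3S)-8-{(1S,2S)-2-acetoxy-1-[3,4-bis(benzyloxy)phenyl]-3-[2,4-bis(benzyloxy)-6-hydroxyphenyl]propyl}-5,7-bis(benzyloxy)-2-[3,4-bis(benzyloxy)phenyl]chroman-3-yl acetate
Product: 8 (2R,3S)-5,7-bis(benzyloxy)-2-[3,4-bis(benzyloxy)phenyl]-8-{(1S,2S)-1-[3,4-bis(benzyloxy)phenyl]-3-[2,4-bis(benzyloxy)-6-hydroxyphenyl]-2-hydroxypropyl}chroman-3-ol
Conditions: K2CO3 (0.3 equiv), MeOH/THF 1:1, rt, argon
Reagents that add atoms: none
Why: Base-catalysed transesterification (Zemplén-type methanolysis) cleaves both secondary acetates at the acyl carbon, so no C–O bond at a stereocentre is broken; all phenols except the one on the opened ring A are still benzyl ethers, so no quinone methide can form.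

**Step 5**
Reactants: 8 (2R,3S)-5,7-bis(benzyloxy)-2-[3,4-bis(benzyloxy)phenyl]-8-{(1S,2S)-1-[3,4-bis(benzyloxy)phenyl]-3-[2,4-bis(benzyloxy)-6-hydroxyphenyl]-2-hydroxypropyl}chroman-3-ol
Product: 9 (2R,3S)-2-(3,4-dihydroxyphenyl)-8-[(1S,2S)-1-(3,4-dihydroxyphenyl)-2-hydroxy-3-(2,4,6-trihydroxyphenyl)propyl]chroman-3,5,7-triol
Conditions: H2 (1 atm), Pd(OH)2 on carbon (20 wt %), THF/MeOH 1:1, rt; filtration under argon, Sephadex LH-20 (EtOH)
Reagents that add atoms: none
Why: Catalytic hydrogenolysis removes the eight aryl benzyl ethers under neutral conditions that leave the flavan C2–O1 bond and all four stereocentres untouched, as in standard procyanidin end-games.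

**Compound list**
1 | (+)-catechin, (2R,3S)-2-(3,4-dihydroxyphenyl)chroman-3,5,7-triol | Oc1cc(O)c2c(c1)O[C@H](c1ccc(O)c(O)c1)[C@@H](O)C2 | starting material
2 | benzyl bromide | BrCc1ccccc1 | starting material
3 | (2R,3S)-5,7-bis(benzyloxy)-2-[3,4-bis(benzyloxy)phenyl]chroman-3-ol | c1ccccc1COc1cc(OCc2ccccc2)c2c(c1)O[C@H](c1ccc(OCc3ccccc3)c(OCc3ccccc3)c1)[C@@H](O)C2 | intermediate
4 | acetic anhydride | CC(=O)OC(C)=O | starting material
5 | (2R,3S)-5,7-bis(benzyloxy)-2-[3,4-bis(benzyloxy)phenyl]chroman-3-yl acetate | c1ccccc1COc1cc(OCc2ccccc2)c2c(c1)O[C@H](c1ccc(OCc3ccccc3)c(OCc3ccccc3)c1)[C@@H](OC(C)=O)C2 | intermediate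
6 | (4S,5S)-4-[3,4-bis(benzyloxy)phenyl]-5-[2,4-bis(benzyloxy)-6-oxidobenzyl]-2-methyl-1,3-dioxolan-2-ylium (4,5-trans zwitterion, not isolated) | CC1=[O+][C@@H](c2ccc(OCc3ccccc3)c(OCc3ccccc3)c2)[C@H](Cc2c([O-])cc(OCc3ccccc3)cc2OCc2ccccc2)O1 | intermediate
7 | (2R,3S)-8-{(1S,2S)-2-acetoxy-1-[3,4-bis(benzyloxy)phenyl]-3-[2,4-bis(benzyloxy)-6-hydroxyphenyl]propyl}-5,7-bis(benzyloxy)-2-[3,4-bis(benzyloxy)phenyl]chroman-3-yl acetate | Oc1cc(OCc2ccccc2)cc(OCc2ccccc2)c1C[C@H](OC(C)=O)[C@@H](c1ccc(OCc2ccccc2)c(OCc2ccccc2)c1)c1c(OCc2ccccc2)cc(OCc2ccccc2)c2c1O[C@H](c1ccc(OCc3ccccc3)c(OCc3ccccc3)c1)[C@@H](OC(C)=O)C2 | intermediate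
8 | (2R,3S)-5,7-bis(benzyloxy)-2-[3,4-bis(benzyloxy)phenyl]-8-{(1S,2S)-1-[3,4-bis(benzyloxy)phenyl]-3-[2,4-bis(benzyloxy)-6-hydroxyphenyl]-2-hydroxypropyl}chroman-3-ol | Oc1cc(OCc2ccccc2)cc(OCc2ccccc2)c1C[C@H](O)[C@@H](c1ccc(OCc2ccccc2)c(OCc2ccccc2)c1)c1c(OCc2ccccc2)cc(OCc2ccccc2)c2c1O[C@H](c1ccc(OCc3ccccc3)c(OCc3ccccc3)c1)[C@@H](O)C2 | intermediate
9 | (2R,3S)-2-(3,4-dihydroxyphenyl)-8-[(1S,2S)-1-(3,4-dihydroxyphenyl)-2-hydroxy-3-(2,4,6-trihydroxyphenyl)propyl]chroman-3,5,7-triol | Oc1cc(O)c(C[C@H](O)[C@@H](c2ccc(O)c(O)c2)c2c(O)cc(O)c3c2O[C@H](c2ccc(O)c(O)c2)[C@@H](O)C3)c(O)c1 | target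

**Step count**
Total steps: 5. Longest linear sequence: 5 (1 → 3 → 5 → 7 → 8 → 9; both halves of the dimer come from the single intermediate 5).

**Steps most likely to fail, with fallbacks**

Step 3 (the proposed new step). The risks are:
- Internal return: the zwitterion 6 can re-close to 5 through its own phenol oxygen. This is non-destructive but lowers the quantum efficiency.
- Over-arylation: product 7 carries a nucleophilic opened ring A and an intact flavan unit that can itself be opened, hence the stop at about 40% conversion.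
- Stereochemical leakage: attack on the open benzylic cation instead of the acetoxonium ion would erode the (1S) selectivity.
- Side oxidation: the benzyl ethers or the product phenol may be oxidised by the photocatalyst.

The fallback uses known chemistry and sets out from 1. Base-induced ring opening of 1 to its B-ring quinone methide in the presence of benzyl mercaptan (aqueous NaOH, pH 12, rt, argon) gives (2S)-1-(benzylsulfanyl)-1-(3,4-dihydroxyphenyl)-3-(2,4,6-trihydroxyphenyl)propan-2-ol F1 as a mixture of C1 epimers. Thiophilic activation of F1 with AgBF4 (THF, 0 °C, dark) in the presence of an excess of 1 regenerates the benzylic cation, which alkylates 1 mainly at C8. This comes back to the route at 9. The price is that the 6-linked regioisomer and the C1 epimer are formed as well and have to be removed on Sephadex LH-20 and by reversed-phase HPLC.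

Step 1. C-benzylation at C6/C8 and base-induced C2 epimerisation of the free polyphenol can depress the yield of 3. The fallback sets out from 1 and protects in the reverse order. Peracetylation (Ac2O, pyridine) gives (2R,3S)-2-(3,4-diacetoxyphenyl)chroman-3,5,7-triyl triacetate F2. The known one-pot exchange of phenolic acetates for benzyl ethers (NaH, BnCl, DMF, about 4 equiv H2O, 0 °C → rt) leaves the aliphatic 3-O-acetate in place. This comes back to the route at 5, bypassing 3 and step 2.

Step 5. Hydrogenolysis of eight benzyl ethers may stall, may hydrogenolyse a benzylic C–O or C–C bond, and delivers an air-sensitive nonaphenol. The fallback sets out from 7 and replaces hydrogenolysis by Lewis-acid dealkylation with the secondary hydroxyls still acetylated. BCl3 with pentamethylbenzene as benzyl-cation scavenger (CH2Cl2, −78 °C) gives (2R,3S)-8-[(1S,2S)-2-acetoxy-1-(3,4-dihydroxyphenyl)-3-(2,4,6-trihydroxyphenyl)propyl]-2-(3,4-dihydroxyphenyl)-5,7-dihydroxychroman-3-yl acetate F3. Acid-catalysed methanolysis (HCl generated from AcCl in MeOH, 0 °C → rt, argon) then removes the two acetates without exposing the free catechols to base. This comes back to the route at 9, bypassing 8.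

**Further compounds**
F1 | step 3 | (2S)-1-(benzylsulfanyl)-1-(3,4-dihydroxyphenyl)-3-(2,4,6-trihydroxyphenyl)propan-2-ol (both C1 epimers) | Oc1cc(O)c(C[C@H](O)C(SCc2ccccc2)c2ccc(O)c(O)c2)c(O)c1
F2 | step 1 | (2R,3S)-2-(3,4-diacetoxyphenyl)chroman-3,5,7-triyl triacetate | CC(=O)Oc1cc(OC(C)=O)c2c(c1)O[C@H](c1ccc(OC(C)=O)c(OC(C)=O)c1)[C@@H](OC(C)=O)C2
F3 | step 5 | (2R,3S)-8-[(1S,2S)-2-acetoxy-1-(3,4-dihydroxyphenyl)-3-(2,4,6-trihydroxyphenyl)propyl]-2-(3,4-dihydroxyphenyl)-5,7-dihydroxychroman-3-yl acetate | Oc1cc(O)cc(O)c1C[C@H](OC(C)=O)[C@@H](c1ccc(O)c(O)c1)c1c(O)cc(O)c2c1O[C@H](c1ccc(O)c(O)c1)[C@@H](OC(C)=O)C2
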